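## Analysis of the target

Compound 15 (C30H32O6) is an open triaryl diether: three benzene rings joined by two diaryl ether oxygens, with no ring to close and no stereocentre. Ring A is a 4-allyl-2-methoxyphenyl group bound through the oxygen on its C1, and ring B, the central ring, carries that oxygen at C1, the oxygen to ring C at C2, a methoxy group at C3 and an allyl group at C5. Ring C carries the ring B oxygen at C1, a free hydroxyl at C2, a methoxy group at C3 and an allyl group at C5. The sensitive groups are the three allyl chains, which move into conjugation under strong base, heat or metal hydrides and do not survive hydrogenation or electrophilic oxidants, and the electron-rich free phenol. The difficulty lies in the two aryl–O–aryl bonds: all rings are electron-rich, the bond at C2 of ring B is flanked by two oxygen substituents, and the two neighbouring oxygens of ring C must be told apart. The strategy rests on one regularity: C1 of ring A and C2 of ring B, the carbons that receive the ether oxygens, each lie para to the allyl-bearing carbon (C4 of ring A, C5 of ring B). In ring C the allyl carbon C5 lies para to the hydroxyl carbon C2 and meta to the ether carbon C1. If each allyl group is written as a formyl group, the two ether carbons become sites for fluoride displacement, the ring C oxygens differ in basicity, and the three aldehydes can later be converted to allyl groups together.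

## Retrosynthetic reasoning

15 ⇒ 14. The last operation is the release of the ring C phenol from its methoxymethyl ether. The phenol cannot stay free during the side-chain chemistry, because a para-hydroxybenzyl chloride would eliminate to a quinone methide and a free phenol would quench the Grignard reagent. An acetal-type ether is chosen because mild acid removes it without touching the alkenes.

14 ⇒ 12 + 13. The three ArCH2–CH=CH2 bonds are cut between the benzylic and the vinylic carbon. This places the double bond at the chain end by construction, with no allyl-metal regiochemistry to control, and treats all three rings alike. The forward reaction must replace three benzylic chlorides by the vinyl group of 13 without homocoupling.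

12 ⇒ 10 ⇒ 9. The chlorides (via the trimesylate 11) come from the benzylic alcohols and these from the aldehydes. The gain is that the three side chains are now formyl groups, each para to an oxygen-bearing carbon.

9 ⇒ 8. Removal of the protecting group in the retrosynthetic sense. The phenol of 8 is the oxygen para to the ring C formyl group, which is the oxygen left unarylated in the preceding step.

8 ⇒ 6 + 7. The bond between the ring C oxygen and C2 of ring B is cut. This carbon is para to the ring B formyl group, so a fluoride there can be displaced. The nucleophile is the dianion of 7, which should react through the oxygen meta to its formyl group. The forward reaction has to form the most hindered ether bond of the molecule and to choose between two oxygens.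

6 ⇒ 5 ⇒ 4 + 1. This is the key disconnection: the bond between the ring B oxygen and C1 of ring A. Ring A is 1 itself, whose fluorine is para to the formyl group. Ring B arrives as phenol 4, which already carries the fluorine needed for the next ether bond. Its formyl group is masked as a dioxolane, so that only one C–F bond in the flask is activated. Hydrolysis of 5 then gives 6 and switches the second fluoride on.

4 ⇒ 3 ⇒ 2 ⇒ 1. The phenol oxygen of ring B is traced back through the pinacol boronate 3 to a C–H bond. Ring B is thus made from the same aldehyde 1, using the fact that the C–H bond next to fluorine is the least hindered one of acetal 2.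

## Alternatives that were turned down

Alternative 1: The bond from the ring C oxygen to C2 of ring B is cut, with ring B carried as a cyclohexane-1,3-dione and aromatised later.
- Forward key step: Rh2(OAc)4, a divalent rhodium carboxylate, decomposes 5-allyl-2-diazocyclohexane-1,3-dione A1. The carbenoid derived from A1 inserts into the O–H bond of 5-allyl-3-methoxy-2-(methoxymethoxy)phenol A2 and gives 5-allyl-2-[5-allyl-3-methoxy-2-(methoxymethoxy)phenoxy]cyclohexane-1,3-dione A3.
- For it: the congested ether bond forms at a non-aromatic carbon, so it needs neither SNAr activation nor copper, and it is less sensitive to the flanking groups than the second displacement of the chosen route. Two allyl groups are in place from the start, one in A1 and one in A2.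
- Against it: the carbenoid can also cyclopropanate the allyl double bonds of A1 and A2 or attack the electron-rich arene of A2. A3 must then be dehydrogenated to 5-allyl-2-[5-allyl-3-methoxy-2-(methoxymethoxy)phenoxy]benzene-1,3-diol A4 with reagents that also attack or isomerise alkenes. A4 has two equivalent hydroxyls, of which one must become a methyl ether and the other the ring A ether, so a statistical step follows. The ring A ether must still be made on a doubly ortho-substituted phenol without activation.
- Comparison: the chosen route fixes the substitution pattern of ring B through purchased arenes, has no alkene present until the second-last step, and needs fewer operations after its key step.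

Alternative 2: The three benzylic C–C bonds are cut at once from a triaryl ether bearing three carboxymethyl groups.
- Forward key step: the tris(1,3-dioxoisoindolin-2-yl) ester A5 is electrolysed with NiCl2(dme), a bipyridine ligand and vinyl bromide A6. Each benzylic radical formed from A5 by loss of CO2 is captured at nickel and vinylated, which gives the methoxymethyl ether of the target A7. A7 has the same structure as 14.
- For it: one operation replaces the three steps from aldehyde to allyl, and it avoids labile benzylic chlorides and a large excess of Grignard reagent. On this point it is stronger than the chosen route.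
- Against it: carboxymethyl groups do not activate any ring carbon, so the two ether bonds must be made by copper couplings at hindered positions, or by the same formyl-activated displacements followed by three one-carbon homologations. Benzylic radicals with para oxygen donors dimerise readily, three radical captures must succeed on one molecule, and the radicals can add to allyl groups already formed. The esters in A5 have acidic α-hydrogens, and A6 is a toxic gas that requires an electrolysis set-up.
- Comparison: both routes pass through the same protected compound, since A7 is identical with 14. The chosen route lets one functional group, the aldehyde, both activate the ether formation and serve as the side-chain precursor.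

Alternative 3: Ring A is built de novo, with the ring A–ring B ether oxygen already in the alkyne partner.
- Forward key step: 5-allyl-1-(ethynyloxy)-3-methoxy-2-(methoxymethoxy)benzene A8 adds across C3 and C6 of methyl 3-bromo-2-oxo-2H-pyran-5-carboxylate A9. The bicyclic adduct of A8 and A9 loses CO2 and gives methyl 3-bromo-4-[5-allyl-3-methoxy-2-(methoxymethoxy)phenoxy]benzoate A10.
- For it: the ether bond does not depend on any activating group, the polarity of the two partners fixes the regiochemistry, and the ring B allyl group can be carried from the start.
- Against it: it constructs a benzene ring that can be bought as 1. Aryl ethynyl ethers such as A8 need strong-base chemistry to make and are thermally fragile at the temperatures that a pyranone such as A9 requires for cycloaddition. The allyl group of A8 is a second dienophile. A10 still needs bromine-to-methoxy exchange, a three-step ester-to-allyl sequence and deprotection. The hardest ether bond, at the doubly flanked ring B oxygen, is then left to an unactivated coupling.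
- Comparison: the chosen route is shorter, uses only purchased arenes, and forms both ether bonds by the same activated displacement.

Key step: step 4

Assumption: 4-fluoro-3-hydroxy-5-methoxybenzaldehyde is not taken to be purchasable. The ring B phenol is therefore made from 1 and kept as its dioxolane 4 through the key step, which leaves only one activated C–F bond in that flask.

## Route

Step 1
Reactants: 1 4-fluoro-3-methoxybenzaldehyde
Product: 2 2-(4-fluoro-3-methoxyphenyl)-1,3-dioxolane
Conditions: ethylene glycol (2 equiv), p-TsOH·H2O (cat.), toluene, reflux, Dean–Stark
Reagents that add atoms: ethylene glycol, OCCO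
Why: Acid-catalysed acetalisation with azeotropic removal of water; a free aldehyde would be reduced or borylated by the boron hydride formed in step 2 and would activate the fluorine too early.

Step 2
Reactants: 2 2-(4-fluoro-3-methoxyphenyl)-1,3-dioxolane
Product: 3 2-[5-(1,3-dioxolan-2-yl)-2-fluoro-3-methoxyphenyl]-4,4,5,5-tetramethyl-1,3,2-dioxaborolane
Conditions: [Ir(OMe)(cod)]2 (1.5 mol %), 4,4'-di-tert-butyl-2,2'-bipyridine (3 mol %), B2pin2 (1.0 equiv), THF, 60 °C
Reagents that add atoms: bis(pinacolato)diboron, CC1(C)OB(OC1(C)C)B1OC(C)(C)C(C)(C)O1
Why: Iridium-catalysed aromatic C–H borylation is sterically controlled: C5–H has only fluorine and hydrogen as neighbours, whereas C2–H lies between methoxy and dioxolanyl and C6–H next to the dioxolanyl group. A C–H bond ortho to fluorine is also electronically preferred, and the acetal, the methyl ether and the C–F bond are inert to the catalyst.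

Step 3
Reactants: 3 2-[5-(1,3-dioxolan-2-yl)-2-fluoro-3-methoxyphenyl]-4,4,5,5-tetramethyl-1,3,2-dioxaborolane
Product: 4 5-(1,3-dioxolan-2-yl)-2-fluoro-3-methoxyphenol
Conditions: NaBO3·4H2O (3 equiv), THF/H2O 1:1, rt; work-up at pH 7
Reagents that add atoms: sodium perborate, [Na+].[O-]OB=O
Why: Oxidation of an arylboronic ester: hydroperoxide adds to boron, the aryl group shifts from boron to oxygen at the same ring carbon, and the borate is hydrolysed. The mildly basic medium and neutral work-up keep the acid-labile dioxolane.

Step 4
Reactants: 4 5-(1,3-dioxolan-2-yl)-2-fluoro-3-methoxyphenol; 1 4-fluoro-3-methoxybenzaldehyde (1.3 equiv)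
Product: 6 4-fluoro-3-(4-formyl-2-methoxyphenoxy)-5-methoxybenzaldehyde, via monoacetal diaryl ether 5 (not isolated)
Conditions: K2CO3 (2 equiv), DMSO, 100 °C, N2; then 2 M aq HCl, THF, rt
Reagents that add atoms: water, O
Why: With K2CO3 in DMSO, phenol 4 is present as its phenoxide, which adds to C4 of 1, the fluorine-bearing carbon para to the formyl group. The resulting cyclohexadienyl anion (a Meisenheimer-type σ-adduct) carries its charge onto the formyl oxygen, and loss of fluoride restores the arene and gives diaryl ether 5. This is the long-established addition–elimination etherification of 4-fluorobenzaldehydes with phenoxides; no ring is closed and no stereocentre is formed. The selectivity needed is that only one C–F bond in the flask reacts: the fluorine of 4 and of 5 sits para to an acetal carbon, which cannot accept the negative charge, and between two oxygen donors, so self-condensation and chain growth cannot start. The formyl group of 1 has no α-hydrogen and adds phenoxide only reversibly. Attack of further phenoxide at the ether carbon of 5 would only exchange identical aryloxy groups. Aqueous HCl in the same flask then hydrolyses the dioxolane, so that 6 emerges with the ring B formyl group para to the remaining fluorine, which is thereby activated for step 5.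

Step 5
Reactants: 6 4-fluoro-3-(4-formyl-2-methoxyphenoxy)-5-methoxybenzaldehyde; 7 3,4-dihydroxy-5-methoxybenzaldehyde (1.1 equiv)
Product: 8 3-[4-formyl-2-(4-formyl-2-methoxyphenoxy)-6-methoxyphenoxy]-4-hydroxy-5-methoxybenzaldehyde
Conditions: 7, KOt-Bu (2.1 equiv), degassed DMSO, rt; then 6, 90 °C, Ar; 1 M HCl work-up
Reagents that add atoms: none
Why: SNAr of a phenoxide on a 4-fluorobenzaldehyde, now at the ring B fluorine that the formyl group freed in step 4 activates from the para position. Of the two oxygens of the dianion of 7, O3 (meta to formyl) is the more basic and less hindered, while O4 is a vinylogous carboxylate between two substituents, so arylation should go to O3. An O-to-O aryl shift through a spiro σ-adduct would lead to the same isomer, because it leaves the better stabilised para-formyl phenoxide free.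

Step 6
Reactants: 8 3-[4-formyl-2-(4-formyl-2-methoxyphenoxy)-6-methoxyphenoxy]-4-hydroxy-5-methoxybenzaldehyde
Product: 9 3-[4-formyl-2-(4-formyl-2-methoxyphenoxy)-6-methoxyphenoxy]-5-methoxy-4-(methoxymethoxy)benzaldehyde
Conditions: MOMCl (1.5 equiv), i-Pr2NEt (2 equiv), CH2Cl2, 0 °C to rt
Reagents that add atoms: chloromethyl methyl ether, COCCl
Why: Williamson-type O-alkylation of the acidic, formyl-conjugated phenol with an α-chloro ether. The methoxymethyl group is inert to hydride, sulfonylation and Grignard reagents and is removed by mild acid, whereas a benzyl ether would need hydrogenolysis and cost the alkenes.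

Step 7
Reactants: 9 3-[4-formyl-2-(4-formyl-2-methoxyphenoxy)-6-methoxyphenoxy]-5-methoxy-4-(methoxymethoxy)benzaldehyde
Product: 10 [3-[4-(hydroxymethyl)-2-[4-(hydroxymethyl)-2-methoxyphenoxy]-6-methoxyphenoxy]-5-methoxy-4-(methoxymethoxy)phenyl]methanol
Conditions: NaBH4 (3 equiv), MeOH/THF, 0 °C
Reagents that add atoms: none
Why: Borohydride reduction of three non-enolisable aryl aldehydes to benzylic alcohols; the ethers, the MOM group and the arenes are untouched.

Step 8
Reactants: 10 [3-[4-(hydroxymethyl)-2-[4-(hydroxymethyl)-2-methoxyphenoxy]-6-methoxyphenoxy]-5-methoxy-4-(methoxymethoxy)phenyl]methanol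
Product: 12 5-(chloromethyl)-1-[4-(chloromethyl)-2-[4-(chloromethyl)-2-methoxyphenoxy]-6-methoxyphenoxy]-3-methoxy-2-(methoxymethoxy)benzene, via trimesylate 11 (not isolated)
Conditions: MsCl (3.6 equiv), Et3N (4.5 equiv), CH2Cl2, 0 °C; then LiCl (6 equiv), DMF, rt; crude product used directly
Reagents that add atoms: methanesulfonyl chloride, CS(=O)(=O)Cl; lithium chloride, [Li+].[Cl-]
Why: Sulfonylation of the primary benzylic alcohols followed by SN2 displacement of mesylate by chloride; each benzylic carbon has a para oxygen donor, which makes the displacement fast. The mesyl groups placed on 11 leave again as methanesulfonate, and the neutral to basic medium spares the MOM ether, which HCl from thionyl chloride would endanger.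

Step 9
Reactants: 12 5-(chloromethyl)-1-[4-(chloromethyl)-2-[4-(chloromethyl)-2-methoxyphenoxy]-6-methoxyphenoxy]-3-methoxy-2-(methoxymethoxy)benzene; 13 vinylmagnesium bromide
Product: 14 5-allyl-1-[4-allyl-2-(4-allyl-2-methoxyphenoxy)-6-methoxyphenoxy]-3-methoxy-2-(methoxymethoxy)benzene
Conditions: 13 (1.0 M in THF, 4.5 equiv), CuI (10 mol % per C–Cl), THF, −20 to 0 °C, slow addition of 12; aq NH4Cl
Reagents that add atoms: vinylmagnesium bromide, C=C[Mg]Br
Why: Copper-catalysed cross-coupling of benzylic halides with a vinyl Grignard reagent: the vinylcuprate formed in the flask substitutes each primary benzylic chloride, so the double bond is terminal from the outset. Slow addition of 12 to excess 13 at low temperature should limit halogen–magnesium exchange and Wurtz-type homocoupling, and the aryl ethers and the MOM group do not react with the Grignard reagent.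

Step 10
Reactants: 14 5-allyl-1-[4-allyl-2-(4-allyl-2-methoxyphenoxy)-6-methoxyphenoxy]-3-methoxy-2-(methoxymethoxy)benzene
Product: 15 4-allyl-2-[4-allyl-2-(4-allyl-2-methoxyphenoxy)-6-methoxyphenoxy]-6-methoxyphenol
Conditions: conc. HCl (cat.), MeOH, 40 °C
Reagents that add atoms: none
Why: Acid-catalysed cleavage of the mixed acetal by transacetalisation to methanol; diaryl ethers, methyl ethers and isolated terminal alkenes are stable to dilute acid at this temperature. Both ortho positions and the para position of the freed phenol are substituted, so the formaldehyde equivalent cannot alkylate the ring.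

## Compound list

1 | 4-fluoro-3-methoxybenzaldehyde | COc1cc(C=O)ccc1F | starting material
2 | 2-(4-fluoro-3-methoxyphenyl)-1,3-dioxolane | COc1cc(C2OCCO2)ccc1F | intermediate
3 | 2-[5-(1,3-dioxolan-2-yl)-2-fluoro-3-methoxyphenyl]-4,4,5,5-tetramethyl-1,3,2-dioxaborolane | COc1cc(C2OCCO2)cc(B3OC(C)(C)C(C)(C)O3)c1F | intermediate
4 | 5-(1,3-dioxolan-2-yl)-2-fluoro-3-methoxyphenol | COc1cc(C2OCCO2)cc(O)c1F | intermediate
5 | 4-[5-(1,3-dioxolan-2-yl)-2-fluoro-3-methoxyphenoxy]-3-methoxybenzaldehyde | COc1cc(C=O)ccc1Oc1cc(C2OCCO2)cc(OC)c1F | intermediate
6 | 4-fluoro-3-(4-formyl-2-methoxyphenoxy)-5-methoxybenzaldehyde | COc1cc(C=O)ccc1Oc1cc(C=O)cc(OC)c1F | intermediate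
7 | 3,4-dihydroxy-5-methoxybenzaldehyde | COc1cc(C=O)cc(O)c1O | starting material
8 | 3-[4-formyl-2-(4-formyl-2-methoxyphenoxy)-6-methoxyphenoxy]-4-hydroxy-5-methoxybenzaldehyde | COc1cc(C=O)ccc1Oc1cc(C=O)cc(OC)c1Oc1cc(C=O)cc(OC)c1O | intermediate
9 | 3-[4-formyl-2-(4-formyl-2-methoxyphenoxy)-6-methoxyphenoxy]-5-methoxy-4-(methoxymethoxy)benzaldehyde | COCOc1c(OC)cc(C=O)cc1Oc1c(OC)cc(C=O)cc1Oc1ccc(C=O)cc1OC | intermediate
10 | [3-[4-(hydroxymethyl)-2-[4-(hydroxymethyl)-2-methoxyphenoxy]-6-methoxyphenoxy]-5-methoxy-4-(methoxymethoxy)phenyl]methanol | COCOc1c(OC)cc(CO)cc1Oc1c(OC)cc(CO)cc1Oc1ccc(CO)cc1OC | intermediate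
11 | tris(methanesulfonate) of triol 10 (each CH2OH as CH2OSO2CH3) | COCOc1c(OC)cc(COS(C)(=O)=O)cc1Oc1c(OC)cc(COS(C)(=O)=O)cc1Oc1ccc(COS(C)(=O)=O)cc1OC | intermediate
12 | 5-(chloromethyl)-1-[4-(chloromethyl)-2-[4-(chloromethyl)-2-methoxyphenoxy]-6-methoxyphenoxy]-3-methoxy-2-(methoxymethoxy)benzene | COCOc1c(OC)cc(CCl)cc1Oc1c(OC)cc(CCl)cc1Oc1ccc(CCl)cc1OC | intermediate
13 | vinylmagnesium bromide | C=C[Mg]Br | starting material
14 | 5-allyl-1-[4-allyl-2-(4-allyl-2-methoxyphenoxy)-6-methoxyphenoxy]-3-methoxy-2-(methoxymethoxy)benzene | COCOc1c(OC)cc(CC=C)cc1Oc1c(OC)cc(CC=C)cc1Oc1ccc(CC=C)cc1OC | intermediate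
15 | 4-allyl-2-[4-allyl-2-(4-allyl-2-methoxyphenoxy)-6-methoxyphenoxy]-6-methoxyphenol | C=CCc1ccc(Oc2cc(CC=C)cc(OC)c2Oc2cc(CC=C)cc(OC)c2O)c(OC)c1 | target

## Step count and risks

Total step count: 10. Longest linear sequence: 10 steps (1 to 15); 7, 13 and the second portion of 1 are purchased and enter directly.

Step 4 (key step). The addition may be slow, because the electrophile is activated by a single formyl group and has a donor methoxy group next to fluorine, and the nucleophile is a hindered ortho-fluorophenoxide. Long heating would then allow displacement of fluoride from 1 by adventitious hydroxide and demethylation of aryl methyl ethers by phenoxide. The fallback sets out from 4 and uses an Ullmann ether coupling with purchased 4-bromo-3-methoxybenzaldehyde (CuI, N,N-dimethylglycine, Cs2CO3, dioxane, 90 °C). The C–O bond then forms at copper and needs no stabilised σ-adduct. It returns to the route at 5, which is hydrolysed to 6 as before. This fallback makes no compound outside the compound list and is entered as F0.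

Step 5. Discrimination between the two oxygens of the catecholate may be incomplete. Substitution at the doubly flanked C–F bond may also be slow enough for aryloxy exchange at the formyl-activated ether carbon of ring A, or for air oxidation of the dianion, to compete. The fallback sets out from 7, which is protected selectively at the more acidic O4 (MOMCl 1.0 equiv, i-Pr2NEt 1.1 equiv, DMF, 0 °C) to give 3-hydroxy-5-methoxy-4-(methoxymethoxy)benzaldehyde F1. Its single phenoxide (Cs2CO3, DMSO, 90 °C) displaces the fluoride of 6 and gives 9 directly, so the route is rejoined at 9 and step 6 is dropped.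

Step 9. Benzyl–magnesium exchange may lead to Wurtz-type homocoupling, which with three reactive sites per molecule means oligomerisation, and the threefold substitution may stay incomplete. The fallback sets out from 10, which is converted with CBr4/PPh3 (CH2Cl2, 0 °C) to 5-(bromomethyl)-1-[4-(bromomethyl)-2-[4-(bromomethyl)-2-methoxyphenoxy]-6-methoxyphenoxy]-3-methoxy-2-(methoxymethoxy)benzene F2. A Stille coupling of F2 with tributyl(vinyl)stannane (Pd(PPh3)4, a zerovalent palladium complex, THF, 60 °C) avoids any benzyl–metal species of the Grignard type and rejoins the route at 14.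

Step 2. Borylation may go in part to C6, next to the dioxolanyl group, if the acetal oxygens direct the catalyst. The fallback sets out from 2 and uses deprotonation ortho to fluorine with lithium 2,2,6,6-tetramethylpiperidide in THF at −78 °C in the presence of B(Oi-Pr)3. Aqueous NH4Cl work-up gives [5-(1,3-dioxolan-2-yl)-2-fluoro-3-methoxyphenyl]boronic acid F3. Here the site is set by C–H acidity next to fluorine rather than by sterics, and trapping in the flask forestalls aryne formation. Oxidation of F3 with NaBO3·4H2O as in step 3 rejoins the route at 4.

## Further compounds

F0 | step 4 | none | none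
F1 | step 5 | 3-hydroxy-5-methoxy-4-(methoxymethoxy)benzaldehyde | COCOc1c(O)cc(C=O)cc1OC
F2 | step 9 | 5-(bromomethyl)-1-[4-(bromomethyl)-2-[4-(bromomethyl)-2-methoxyphenoxy]-6-methoxyphenoxy]-3-methoxy-2-(methoxymethoxy)benzene | COCOc1c(OC)cc(CBr)cc1Oc1c(OC)cc(CBr)cc1Oc1ccc(CBr)cc1OC
F3 | step 2 | [5-(1,3-dioxolan-2-yl)-2-fluoro-3-methoxyphenyl]boronic acid | COc1cc(C2OCCO2)cc(B(O)O)c1F
A1 | alternative 1 | 5-allyl-2-diazocyclohexane-1,3-dione | C=CCC1CC(=O)C(=[N+]=[N-])C(=O)C1
A2 | alternative 1 | 5-allyl-3-methoxy-2-(methoxymethoxy)phenol | C=CCc1cc(O)c(OCOC)c(OC)c1
A3 | alternative 1 | 5-allyl-2-[5-allyl-3-methoxy-2-(methoxymethoxy)phenoxy]cyclohexane-1,3-dione | C=CCC1CC(=O)C(Oc2cc(CC=C)cc(OC)c2OCOC)C(=O)C1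
A4 | alternative 1 | 5-allyl-2-[5-allyl-3-methoxy-2-(methoxymethoxy)phenoxy]benzene-1,3-diol | C=CCc1cc(O)c(Oc2cc(CC=C)cc(OC)c2OCOC)c(O)c1
A5 | alternative 2 | tris(1,3-dioxoisoindolin-2-yl) ester of the triacetic acid analogue of 14 (each allyl group replaced by CH2CO2H) | COCOc1c(OC)cc(CC(=O)ON2C(=O)c3ccccc3C2=O)cc1Oc1c(OC)cc(CC(=O)ON2C(=O)c3ccccc3C2=O)cc1Oc1ccc(CC(=O)ON2C(=O)c3ccccc3C2=O)cc1OC
A6 | alternative 2 | vinyl bromide | C=CBr
A7 | alternative 2 | 5-allyl-1-[4-allyl-2-(4-allyl-2-methoxyphenoxy)-6-methoxyphenoxy]-3-methoxy-2-(methoxymethoxy)benzene | C=CCc1ccc(Oc2cc(CC=C)cc(OC)c2Oc2cc(CC=C)cc(OC)c2OCOC)c(OC)c1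
A8 | alternative 3 | 5-allyl-1-(ethynyloxy)-3-methoxy-2-(methoxymethoxy)benzene | C#COc1cc(CC=C)cc(OC)c1OCOC
A9 | alternative 3 | methyl 3-bromo-2-oxo-2H-pyran-5-carboxylate | COC(=O)C1=COC(=O)C(Br)=C1
A10 | alternative 3 | methyl 3-bromo-4-[5-allyl-3-methoxy-2-(methoxymethoxy)phenoxy]benzoate | COC(=O)c1ccc(Oc2cc(CC=C)cc(OC)c2OCOC)c(Br)c1
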